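**Structural features**

Betaethrin A (15) is two tetrasubstituted benzene rings joined by one diaryl ether oxygen; it has no stereocentre, so there are no neighbouring stereocentres to relate. Ring A carries the methyl ester on C1, between the C2 hydroxyl and the ether carbon C6, and a methyl group on C4. Ring B carries the ether carbon C1' between the C2' hydroxyl and the acetoxymethyl group on C6', and a methoxy group on C4'. Both ether carbons therefore have two ortho substituents, and the two adjacent oxygens of ring B (O1' in the ether, O2' as free hydroxyl) differ only in their relation to the C6' side chain. The fragile parts are the primary benzylic acetate (lost to alkoxide, hydroxide or acidic alcohol, and able to ionise under strong Lewis acids), ring B at the free catechol stage (air oxidation), and the ether itself in base, because a phenoxide on O2' could take ring A over from O1' by adding to the ester-activated C6. The real difficulty is to make the hindered C6–O–C1' bond on the correct one of two neighbouring ring B oxygens. The feature that answers both is that the ester carbon on C1 and the oxygen on C2' are each ortho to the ether link. Tied together they form a seven-membered lactone (C1–CO–O2'–C2'–C1'–O–C6), which makes the etherification intramolecular, fixes which oxygen becomes the ether, and on methanolysis returns CO2CH3 on C1 and OH on C2'.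

**Logic of the disconnections**

15 to 14: the O–CH2OCH3 bond on the C2 oxygen of ring A is cut. The hydroxyl has to stay masked through the organolithium, copper, hydride and alkoxide steps, and this acetal is also the directing group for the ring A metalation. Nothing is gained in skeleton, but every earlier step depends on it. The demand is an unmasking that spares the benzylic acetate and the methyl ester, hence a mild Lewis acid with a thiol scavenger and no alcohol solvent.

14 to 13: the bond between the C6' benzylic carbon and the acetate oxygen is cut. The acetate cannot survive the methoxide that opens the lactone, so it must come after that step. The gain is a simple diol. The demand is esterification of the primary alcohol in the presence of the free C2' phenol, which is met by activating the alcohol and not the acyl group.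

13 to 11 (through 12): the ester O–CH3 bond is cut and the carbonyl carbon is rejoined to O2'; the hydroxymethyl group goes back to the formyl group. The gain is that one ring holds the ester, the ether and the C2' oxygen, so the two ring B oxygens need no separate protecting groups. The demand is that the aldehyde is reduced before methoxide is added, so that no formyl-stabilised phenoxide can serve as leaving group for an aryl shift from O1' to O2', and that the hydride spares the lactone.

11 to 10: the O1'–C6 aryl ether bond inside the seven-membered ring is cut. This is the most hindered bond of the target, and cutting it while the ester tether is in place leaves two benzene rings joined only by an acyl–oxygen bond. The demand is a phenoxide on O1', a halide on C6, and an acyl group that stays on O2'. For that reason the C6' carbon is kept as the formyl group in 10 and is not reduced or acetylated earlier: it chelates the O1' hydroxyl and makes its phenoxide the preferred anion.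

10 to 5 and 8 (through 9): the acyl C–O2' bond is cut. This is the most convergent cut and gives two pieces of similar size. The demand is activation of a 2,6-disubstituted acid without acid (the acetal is next to the carboxyl) and acylation of only the non-chelated hydroxyl of 8. A weak base is used so that the neutral hydroxyl reacts, and the same isomer is the thermodynamic one.

5 to 2 and 3 (through 4): the C1–carboxyl bond is cut. C1 lies between bromine and the acetal oxygen and carries the most acidic ring hydrogen, so 3 can be introduced there directly. The demand is an amide base at low temperature (no bromine–lithium exchange, no aryne) and a cold, mild acidification.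

2 to 1: the O–CH2OCH3 bond is cut, giving the commercial phenol.

8 to 7 to 6: the C–OH bond next to the existing hydroxyl is cut back to C–Br and then to C–H. The existing hydroxyl directs the halogen to the only free ortho position and then assists its copper-mediated replacement. The gain is the commercial aldehyde 6. The demand is exclusion of air while the catecholate is in hot alkali.

**Other disconnections considered**

Alternative 1: Ring A is cut at C1–C2, C5–C6 and C2–C3, giving 3-methylcyclobut-2-en-1-one A1 and the ring B ethynyl ether A2, in which O1' already carries the alkyne and the other two oxygens are triisopropylsilyl ethers.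
- Forward step: heating A1 with A2 should open the four-membered ring to a vinylketene, add it to the alkyne in a [2+2] step (C1–C2, C5–C6), reopen the new cyclobutenone and close the dienylketene by 6π electrocyclisation (C2–C3) to the phenol A3.
- In favour: the 1,3,5-pattern of ring A follows from the mechanism. The ether oxygen is never forced between two hindered aryl carbons; on that point the alternative is better than the chosen plan. It is also better in having no acyl-shift question and no metal.
- Against: A3 lacks the C1 ester carbon, which must be added afterwards between two oxygens (protection, ortho-metalation, carboxylation). A2 still needs the O1'/O2' differentiation of the ring B catechol, now by protecting groups, and an ethynyl ether on a di-ortho-substituted phenol. A1 is volatile, prone to polymerise and not a stock chemical. After desilylation the benzylic alcohol must again be acetylated beside free phenols, so it is equal to the chosen plan on that point.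
- Comparison: on structure it postpones the most congested carbon (C1); on step economy it is clearly longer, an estimated fourteen to sixteen operations against nine.

Alternative 2: Ring A is cut at C4–C5 and C1–C6, giving methyl 4-(methoxymethoxy)-6-methyl-2-oxo-2H-pyran-3-carboxylate A4 and the ring B ethynyl ether A5 (acetal on O2', silyl ether on the benzylic oxygen).
- Forward step: [4+2] addition of A5 across C3 and C6 of A4, then loss of carbon dioxide (3) by retro-[4+2], should give the diaryl ether A6.
- In favour: ring A arrives with all four substituents, including the methyl ester. No lactone has to be opened by methoxide, so there is no phenoxide stage at which ring A could migrate; here it is better than the chosen plan. The polarity is matched (nucleophilic alkyne carbon to C6 of the electron-poor pyrone). Because O2' is still protected when the silyl ether is exchanged for acetate, the acetylation needs no chemoselectivity, also better than the chosen plan.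
- Against: the alkoxy group on C4 and the methyl group on the reacting C6 make A4 a sluggish diene, so high temperatures are to be expected, and aryl ethynyl ethers polymerise or hydrate under such conditions. A5 needs three different oxygen functions on ring B, built from the same catechol aldehyde 8 in about eight steps.
- Comparison: the mechanism is metal-free and operationally simple (equal or better), but the key step is thermally demanding and the total comes to an estimated fourteen operations against nine.

Alternative 3: Ring B is cut at C5'–C6', giving the open-chain aryloxy diketone A7, with C6' as a ketone beside a dimethyl acetal and C3'–C5' as a beta-methoxy enone.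
- Forward step: an excess of a lithium silylamide base should deprotonate C1' and then the C5' methyl group, whose vinylogous enolate adds to the C6' ketone; loss of water and enolisation give the phenol A8.
- In favour: the oxygen pattern of ring B is written into the chain, so O1' is the ether and O2' the free hydroxyl without any differentiation of a catechol; on this point it is better than the chosen plan. Ring A carries its methyl ester throughout.
- Against: once C1' is deprotonated, the C6' carbonyl is part of a delocalised enolate and a poor electrophile. The C1' carbanion sits in position for a Dieckmann-type attack on the ring A ester (five-membered benzofuranone). The aryloxide can be lost by elimination. A7 itself, a 2-aryloxy-1,3-diketone flanked by a keto acetal, has no short preparation. After A8 the acetal must still be hydrolysed and the chosen endgame (reduction, selective acetylation, acetal removal from ring A) repeated.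
- Comparison: the idea is attractive on structure, the weakest of the four on mechanism, and no shorter.

Key step: step 6

Remark on the chemistry: ring A is numbered C1 (ester carbon) to C6 (ether carbon) and ring B C1' (ether carbon) to C6' (acetoxymethyl carbon). With this numbering 10 and 11 map atom for atom onto 15, so their constitutions need no correction. As 15 has no stereocentre, no SMILES of the route carries a stereodescriptor.

**Route**

Step 1
Reactants: 1 3-bromo-5-methylphenol
Product: 2 1-bromo-3-(methoxymethoxy)-5-methylbenzene
Conditions: MOMCl, i-Pr2NEt, CH2Cl2, 0 °C to rt
Reagents that add atoms: chloromethyl methyl ether, COCCl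
Why: O-alkylation of the phenol (MOM ether formation); the acetal is stable to the amide base and to all later basic steps and serves as the directing group in step 2.

Step 2
Reactants: 2 1-bromo-3-(methoxymethoxy)-5-methylbenzene; 3 carbon dioxide
Product: 5 2-bromo-6-(methoxymethoxy)-4-methylbenzoic acid, via aryllithium 4 (not isolated)
Conditions: LiN(i-Pr)2, THF, −78 °C; dry CO2, −78 °C to 0 °C; cold 1 M HCl to pH 3
Reagents that add atoms: none
Why: Directed ortho-metalation and carboxylation: the amide base removes the ring hydrogen flanked by Br and OMOM (the most acidic, with lithium held by the acetal oxygens) without bromine–lithium exchange, and at −78 °C aryllithium 4 should not lose LiBr to an aryne before 3 traps it; brief cold acidification frees the acid without touching the acetal.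

Step 3
Reactants: 6 2-hydroxy-5-methoxybenzaldehyde
Product: 7 3-bromo-2-hydroxy-5-methoxybenzaldehyde
Conditions: Br2, NaOAc, AcOH, rt
Reagents that add atoms: bromine, BrBr
Why: Electrophilic aromatic bromination: the hydroxyl is the strongest director and its para position is blocked by the methoxy group, so bromine should enter at the free ortho position C3; acetate buffers the HBr.

Step 4
Reactants: 7 3-bromo-2-hydroxy-5-methoxybenzaldehyde
Product: 8 2,3-dihydroxy-5-methoxybenzaldehyde
Conditions: NaOH (aq, 6 equiv), CuSO4·5H2O (10 mol%), H2O, reflux, argon; then HCl (aq) to pH 2
Reagents that add atoms: sodium hydroxide, [Na+].[OH-]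
Why: Copper-mediated hydroxide substitution of an ortho-halophenol (Ullmann-type hydroxylation), the reaction type that converts bromovanillins into catechol aldehydes; the neighbouring phenoxide holds copper beside the C–Br bond and, being conjugated with the formyl group, protects the aldehyde from disproportionation, while argon prevents oxidation of the catecholate.

Step 5
Reactants: 5 2-bromo-6-(methoxymethoxy)-4-methylbenzoic acid; 8 2,3-dihydroxy-5-methoxybenzaldehyde
Product: 10 3-formyl-2-hydroxy-5-methoxyphenyl 2-bromo-6-(methoxymethoxy)-4-methylbenzoate, via acid chloride 9 (not isolated)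
Conditions: 1-chloro-N,N,2-trimethylprop-1-en-1-amine, CH2Cl2, 0 °C to rt; then 8 (1.2 equiv), pyridine, DMAP (cat.), CH2Cl2, 0 °C to rt
Reagents that add atoms: none
Why: The alpha-chloroenamine makes acid chloride 9 without releasing HCl, so the acetal is safe, and the small acyl chloride overcomes the 2,6-disubstitution of the acid; with pyridine and DMAP (nucleophilic catalysis, no phenoxide) the acylpyridinium is taken by the free, non-chelated hydroxyl of 8 (O2'). This ester is also the thermodynamic isomer because it keeps the hydroxyl–formyl hydrogen bond, so any ester formed on the other oxygen should shift over.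

Step 6
Reactants: 10 3-formyl-2-hydroxy-5-methoxyphenyl 2-bromo-6-(methoxymethoxy)-4-methylbenzoate
Product: 11 8-methoxy-1-(methoxymethoxy)-3-methyl-11-oxo-11H-dibenzo[b,e][1,4]dioxepine-6-carbaldehyde
Conditions: CuI (20 mol%), N,N-dimethylglycine (40 mol%), Cs2CO3 (2 equiv), 1,4-dioxane (0.01 M), 90 °C, argon
Reagents that add atoms: none
Why: Cs2CO3 deprotonates the formyl-chelated C1' hydroxyl and the phenoxide binds the dimethylglycinate-ligated monovalent copper centre; the C6–Br bond, activated and pre-coordinated through the ortho ester carbonyl, adds oxidatively to give an eight-membered aryl(phenoxo) cupracycle of trivalent copper, and C–O reductive elimination forms O–C6 and returns monovalent copper. The closest known reaction type is the amino-acid-promoted intramolecular Ullmann diaryl ether synthesis that turns 2-halo depsides into depsidones. The one ring closed is the seven-membered dioxepinone (C1–CO–O2'–C2'–C1'–O–C6), closed at the aryl C6–O bond by contraction of the cupracycle; the ester tether turns a coupling of two di-ortho-substituted partners into an intramolecular one. No stereocentre is formed. The selectivity needed is regiochemical: the ether must grow from O1', so the aroyl group has to stay on O2'. The formyl group secures this because the O1' phenoxide, conjugated and chelated to it, is the more stable anion, and the 2,6-disubstituted aroyl carbonyl resists the tetrahedral intermediate that an O-to-O acyl shift needs. High dilution suppresses intermolecular etherification, and anhydrous carbonate in an aprotic solvent spares the aryl ester.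

Step 7
Reactants: 11 8-methoxy-1-(methoxymethoxy)-3-methyl-11-oxo-11H-dibenzo[b,e][1,4]dioxepine-6-carbaldehyde
Product: 13 methyl 2-[2-hydroxy-6-(hydroxymethyl)-4-methoxyphenoxy]-6-(methoxymethoxy)-4-methylbenzoate, via hydroxymethyl depsidone 12 (not isolated)
Conditions: NaBH4 (0.5 equiv), THF/MeOH 4:1, −10 °C; then NaOMe (1.5 equiv), MeOH, 0 °C; cold 1 M HCl to pH 5
Reagents that add atoms: sodium methoxide, C[O-].[Na+]
Why: Borohydride reduces the aryl aldehyde within minutes in the cold while the hindered lactone carbonyl is attacked far more slowly; methoxide then opens the strained aryl lactone by transesterification (the known alkoxide cleavage of depsidones), giving the methyl ester and the C2' phenol in one event. Reducing first removes the formyl group that would make the O1' phenoxide a good leaving group for a Smiles-type aryl shift to O2'; lactone opening during the reduction would lead to the same product 13.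

Step 8
Reactants: 13 methyl 2-[2-hydroxy-6-(hydroxymethyl)-4-methoxyphenoxy]-6-(methoxymethoxy)-4-methylbenzoate
Product: 14 methyl 2-[2-(acetoxymethyl)-6-hydroxy-4-methoxyphenoxy]-6-(methoxymethoxy)-4-methylbenzoate
Conditions: AcOH (2 equiv), PPh3, DIAD, THF, 0 °C to rt
Reagents that add atoms: acetic acid, CC(=O)O
Why: Mitsunobu esterification: the primary benzylic alcohol is activated as its oxyphosphonium salt and displaced by acetate, the only pronucleophile acidic enough (about five pK units below the phenol) to be deprotonated by the betaine, so the C2' hydroxyl is not acylated; the benzylic carbon is neither ortho nor para to a free hydroxyl, so no quinone methide can form.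

Step 9
Reactants: 14 methyl 2-[2-(acetoxymethyl)-6-hydroxy-4-methoxyphenoxy]-6-(methoxymethoxy)-4-methylbenzoate
Product: 15 Betaethrin A, methyl 2-[2-(acetoxymethyl)-6-hydroxy-4-methoxyphenoxy]-6-hydroxy-4-methylbenzoate
Conditions: ZnBr2, n-PrSH, CH2Cl2, 0 °C
Reagents that add atoms: none
Why: Lewis acid-assisted thiolysis of the MOM acetal: zinc coordinates the acetal (helped by the neighbouring ester carbonyl) and the thiol takes the methoxymethyl group as an O,S-acetal, so no free oxocarbenium ion remains to alkylate ring B; the brief, cold, alcohol-free conditions are of a kind known to tolerate acetates and methyl esters.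

**Compound list**

1 | 3-bromo-5-methylphenol | Cc1cc(O)cc(Br)c1 | starting material
2 | 1-bromo-3-(methoxymethoxy)-5-methylbenzene | COCOc1cc(C)cc(Br)c1 | intermediate
3 | carbon dioxide | O=C=O | starting material
4 | [2-bromo-6-(methoxymethoxy)-4-methylphenyl]lithium | [Li]c1c(Br)cc(C)cc1OCOC | intermediate
5 | 2-bromo-6-(methoxymethoxy)-4-methylbenzoic acid | COCOc1cc(C)cc(Br)c1C(=O)O | intermediate
6 | 2-hydroxy-5-methoxybenzaldehyde | COc1ccc(O)c(C=O)c1 | starting material
7 | 3-bromo-2-hydroxy-5-methoxybenzaldehyde | COc1cc(Br)c(O)c(C=O)c1 | intermediate
8 | 2,3-dihydroxy-5-methoxybenzaldehyde | COc1cc(O)c(O)c(C=O)c1 | intermediate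
9 | 2-bromo-6-(methoxymethoxy)-4-methylbenzoyl chloride | COCOc1cc(C)cc(Br)c1C(=O)Cl | intermediate
10 | 3-formyl-2-hydroxy-5-methoxyphenyl 2-bromo-6-(methoxymethoxy)-4-methylbenzoate | COCOc1cc(C)cc(Br)c1C(=O)Oc1cc(OC)cc(C=O)c1O | intermediate
11 | 8-methoxy-1-(methoxymethoxy)-3-methyl-11-oxo-11H-dibenzo[b,e][1,4]dioxepine-6-carbaldehyde | COCOc1cc(C)cc2Oc3c(C=O)cc(OC)cc3OC(=O)c12 | intermediate
12 | 6-(hydroxymethyl)-8-methoxy-1-(methoxymethoxy)-3-methyl-11H-dibenzo[b,e][1,4]dioxepin-11-one | COCOc1cc(C)cc2Oc3c(CO)cc(OC)cc3OC(=O)c12 | intermediate
13 | methyl 2-[2-hydroxy-6-(hydroxymethyl)-4-methoxyphenoxy]-6-(methoxymethoxy)-4-methylbenzoate | COC(=O)c1c(OCOC)cc(C)cc1Oc1c(O)cc(OC)cc1CO | intermediate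
14 | methyl 2-[2-(acetoxymethyl)-6-hydroxy-4-methoxyphenoxy]-6-(methoxymethoxy)-4-methylbenzoate | COC(=O)c1c(OCOC)cc(C)cc1Oc1c(O)cc(OC)cc1COC(C)=O | intermediate
15 | Betaethrin A, methyl 2-[2-(acetoxymethyl)-6-hydroxy-4-methoxyphenoxy]-6-hydroxy-4-methylbenzoate | COC(=O)c1c(O)cc(C)cc1Oc1c(O)cc(OC)cc1COC(C)=O | target

**Step count and risk**

Total: 9 steps. Longest linear sequence: 7 steps (steps 1, 2, 5, 6, 7, 8, 9 from 1; the branch from 6 through steps 3, 4, 5 to 9 is equally long).

Step 6 (key step). The coupling may be slow: the nucleophile is a chelated, formyl-conjugated phenoxide that can also sequester copper, and both carbons are di-ortho-substituted. During a slow reaction the aroyl group could shift to O1' and the ring then close from O2' (the more nucleophilic phenoxide, so the formyl lock is a bias and not a guarantee), the aryl ester could be cleaved, or the bromide reduced. The fallback replaces copper catalysis by addition–elimination at a C–F bond; it sets out from 8 and returns at 11. Purchased 3-fluoro-5-methylphenol F1 is protected with MOMCl and i-Pr2NEt to 1-fluoro-3-(methoxymethoxy)-5-methylbenzene F2. This is lithiated between F and OMOM with LiN(i-Pr)2 at −78 °C to [2-fluoro-6-(methoxymethoxy)-4-methylphenyl]lithium F3 and carboxylated with 3 to 2-fluoro-6-(methoxymethoxy)-4-methylbenzoic acid F4. Activation as in step 5 gives 2-fluoro-6-(methoxymethoxy)-4-methylbenzoyl chloride F5, which acylates 8 under the conditions of step 5 to 3-formyl-2-hydroxy-5-methoxyphenyl 2-fluoro-6-(methoxymethoxy)-4-methylbenzoate F6. K2CO3 in DMF at 60–90 °C should then close F6 to 11 through a Meisenheimer adduct at the ester-activated C6.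

Step 5. Acylation may occur at the chelated oxygen or on both oxygens, the O-to-O equilibration may be slow because the acyl group is hindered, and the acetal next to the acyl chloride may be lost during activation. The fallback differentiates the two oxygens by protection; it sets out from 7 and returns at 10. Compound 7 is alkylated with 4-methoxybenzyl chloride and K2CO3 in DMF to 3-bromo-5-methoxy-2-[(4-methoxybenzyl)oxy]benzaldehyde F7. Miyaura borylation (bis(pinacolato)diboron, Pd(dppf)Cl2, KOAc, dioxane, 80 °C) gives 5-methoxy-2-[(4-methoxybenzyl)oxy]-3-(4,4,5,5-tetramethyl-1,3,2-dioxaborolan-2-yl)benzaldehyde F8, and NaBO3·4H2O in THF/H2O oxidises it to 3-hydroxy-5-methoxy-2-[(4-methoxybenzyl)oxy]benzaldehyde F9. Its only hydroxyl is acylated with 9 (pyridine, DMAP) to 3-formyl-5-methoxy-2-[(4-methoxybenzyl)oxy]phenyl 2-bromo-6-(methoxymethoxy)-4-methylbenzoate F10, and DDQ in CH2Cl2/pH 7 buffer removes the benzyl ether to give 10.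

Step 4. The substitution may stall, traces of air may oxidise the catecholate to quinone-derived tars, and the aldehyde may disproportionate in hot alkali. The fallback brings in the oxygen by formylation and oxidation; it sets out from 6 and returns at 8. Duff formylation of 6 (hexamethylenetetramine, CF3CO2H, reflux, then aqueous acid) gives 2-hydroxy-5-methoxybenzene-1,3-dicarbaldehyde F11. A Dakin oxidation with one equivalent of H2O2 in cold aqueous NaOH converts one formyl group through 3-formyl-2-hydroxy-5-methoxyphenyl formate F12, hydrolysed in the same flask, into the hydroxyl of 8.

Step 7. Hydride may attack the activated aryl lactone as well as the aldehyde, and at the phenoxide stage ring A may migrate between the ring B oxygens or to the benzylic alkoxide if the basic mixture is kept too long or too warm. The fallback separates the two operations in the opposite order and uses a weaker base; it sets out from 11 and returns at 13. K2CO3 in MeOH at 0 °C, quenched as soon as the lactone is consumed, gives methyl 2-(2-formyl-6-hydroxy-4-methoxyphenoxy)-6-(methoxymethoxy)-4-methylbenzoate F13, in which only an inert hindered methyl ester remains. NaBH4 in MeOH at 0 °C then reduces the aldehyde to 13. This order accepts the formyl-biased aryl shift as its own risk, which the short, cold carbonate treatment is meant to contain.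

Step 9. The Lewis acid may ionise the ortho-aryloxy benzylic acetate with capture by the thiol, or the acetal cleavage may be incomplete at the low temperature needed to prevent this. The fallback changes the order so that no acetate is present when the acetal is removed; it sets out from 13 and returns at 15. ZnBr2 and n-PrSH in CH2Cl2 at 0 °C convert 13 into methyl 2-hydroxy-6-[2-hydroxy-6-(hydroxymethyl)-4-methoxyphenoxy]-4-methylbenzoate F14. The Mitsunobu esterification of step 8 (AcOH, PPh3, DIAD) then gives 15 directly, the chelated ring A hydroxyl being an even poorer pronucleophile than the ring B phenol.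

Step 8. Activation of the hindered benzylic alcohol may be slow, and the phenol may then compete as nucleophile and give benzyl aryl ether oligomers. The fallback uses exhaustive acylation followed by selective removal of the phenolic acetate; it sets out from 13 and returns at 14. Ac2O, pyridine and DMAP give methyl 2-[2-(acetyloxy)-6-[(acetyloxy)methyl]-4-methoxyphenoxy]-6-(methoxymethoxy)-4-methylbenzoate F15. Pyrrolidine in CH2Cl2 at 0 °C should cleave only the aryl acetate, whose phenoxide is by far the better leaving group, to give 14.

**Further compounds**

F1 | step 6 | 3-fluoro-5-methylphenol (purchased) | Cc1cc(O)cc(F)c1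
F2 | step 6 | 1-fluoro-3-(methoxymethoxy)-5-methylbenzene | COCOc1cc(C)cc(F)c1
F3 | step 6 | [2-fluoro-6-(methoxymethoxy)-4-methylphenyl]lithium | [Li]c1c(F)cc(C)cc1OCOC
F4 | step 6 | 2-fluoro-6-(methoxymethoxy)-4-methylbenzoic acid | COCOc1cc(C)cc(F)c1C(=O)O
F5 | step 6 | 2-fluoro-6-(methoxymethoxy)-4-methylbenzoyl chloride | COCOc1cc(C)cc(F)c1C(=O)Cl
F6 | step 6 | 3-formyl-2-hydroxy-5-methoxyphenyl 2-fluoro-6-(methoxymethoxy)-4-methylbenzoate | COCOc1cc(C)cc(F)c1C(=O)Oc1cc(OC)cc(C=O)c1O
F7 | step 5 | 3-bromo-5-methoxy-2-[(4-methoxybenzyl)oxy]benzaldehyde | COc1ccc(COc2c(Br)cc(OC)cc2C=O)cc1
F8 | step 5 | 5-methoxy-2-[(4-methoxybenzyl)oxy]-3-(4,4,5,5-tetramethyl-1,3,2-dioxaborolan-2-yl)benzaldehyde | COc1ccc(COc2c(B3OC(C)(C)C(C)(C)O3)cc(OC)cc2C=O)cc1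
F9 | step 5 | 3-hydroxy-5-methoxy-2-[(4-methoxybenzyl)oxy]benzaldehyde | COc1ccc(COc2c(O)cc(OC)cc2C=O)cc1
F10 | step 5 | 3-formyl-5-methoxy-2-[(4-methoxybenzyl)oxy]phenyl 2-bromo-6-(methoxymethoxy)-4-methylbenzoate | COCOc1cc(C)cc(Br)c1C(=O)Oc1cc(OC)cc(C=O)c1OCc1ccc(OC)cc1
F11 | step 4 | 2-hydroxy-5-methoxybenzene-1,3-dicarbaldehyde | COc1cc(C=O)c(O)c(C=O)c1
F12 | step 4 | 3-formyl-2-hydroxy-5-methoxyphenyl formate | COc1cc(OC=O)c(O)c(C=O)c1
F13 | step 7 | methyl 2-(2-formyl-6-hydroxy-4-methoxyphenoxy)-6-(methoxymethoxy)-4-methylbenzoate | COC(=O)c1c(OCOC)cc(C)cc1Oc1c(O)cc(OC)cc1C=O
F14 | step 9 | methyl 2-hydroxy-6-[2-hydroxy-6-(hydroxymethyl)-4-methoxyphenoxy]-4-methylbenzoate | COC(=O)c1c(O)cc(C)cc1Oc1c(O)cc(OC)cc1CO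
F15 | step 8 | methyl 2-[2-(acetyloxy)-6-[(acetyloxy)methyl]-4-methoxyphenoxy]-6-(methoxymethoxy)-4-methylbenzoate | COC(=O)c1c(OCOC)cc(C)cc1Oc1c(OC(C)=O)cc(OC)cc1COC(C)=O
A1 | alternative 1 | 3-methylcyclobut-2-en-1-one | CC1=CC(=O)C1
A2 | alternative 1 | 2-(ethynyloxy)-5-methoxy-1-[(triisopropylsilyl)oxy]-3-{[(triisopropylsilyl)oxy]methyl}benzene | C#COc1c(O[Si](C(C)C)(C(C)C)C(C)C)cc(OC)cc1CO[Si](C(C)C)(C(C)C)C(C)C
A3 | alternative 1 | 3-methyl-5-{4-methoxy-2-[(triisopropylsilyl)oxy]-6-{[(triisopropylsilyl)oxy]methyl}phenoxy}phenol | Cc1cc(O)cc(Oc2c(O[Si](C(C)C)(C(C)C)C(C)C)cc(OC)cc2CO[Si](C(C)C)(C(C)C)C(C)C)c1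
A4 | alternative 2 | methyl 4-(methoxymethoxy)-6-methyl-2-oxo-2H-pyran-3-carboxylate | COCOC1=C(C(=O)OC)C(=O)OC(C)=C1
A5 | alternative 2 | tert-butyl{[2-(ethynyloxy)-5-methoxy-3-(methoxymethoxy)phenyl]methoxy}dimethylsilane | C#COc1c(OCOC)cc(OC)cc1CO[Si](C)(C)C(C)(C)C
A6 | alternative 2 | methyl 2-[2-({[tert-butyl(dimethyl)silyl]oxy}methyl)-4-methoxy-6-(methoxymethoxy)phenoxy]-6-(methoxymethoxy)-4-methylbenzoate | COC(=O)c1c(OCOC)cc(C)cc1Oc1c(OCOC)cc(OC)cc1CO[Si](C)(C)C(C)(C)C
A7 | alternative 3 | methyl 2-{[(5E)-1,1,6-trimethoxy-2,4-dioxohept-5-en-3-yl]oxy}-6-(methoxymethoxy)-4-methylbenzoate (racemic at the enolisable C3) | COC(=O)c1c(OCOC)cc(C)cc1OC(C(=O)C(OC)OC)C(=O)/C=C(\C)OC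
A8 | alternative 3 | methyl 2-[2-(dimethoxymethyl)-6-hydroxy-4-methoxyphenoxy]-6-(methoxymethoxy)-4-methylbenzoate | COC(=O)c1c(OCOC)cc(C)cc1Oc1c(O)cc(OC)cc1C(OC)OC
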